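**Plan**

Cuts: first the two hemiketal bonds O1–C2 and O1'–C2' together with the C2/C2' carbonyl oxygens, which leads back to a biaryl bis(ortho-hydroxypropiophenone). Then C5–O and C5'–O are cut, and last the biaryl bond C7–C7', which leaves a 3-iodo derivative of 2',4',6'-trihydroxypropiophenone.
Enabling feature (benzofuranone numbering): in each benzene ring C5 is para to C7a, the carbon that bears O1. While the furanone rings are open, C7a–OH is a free, ketone-chelated phenol, its ortho carbons C3a and C7 are substituted, and C5 is the only ring C–H. Each 4,5,6,7a-tetraoxygenated ring is therefore an acylphloroglucinol ring plus one oxygen para to a phenol.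
Forward order: both benzene rings come with the starting ketone. Chelation tells its three hydroxyls apart (benzyl on O6, methyl on O4, O7a left free). C7 is iodinated and C7–C7' is joined by Ullmann coupling. One persulfate oxidation brings in both C5 oxygens, and the two furanone rings close last and together when the propionyl CH2 groups are oxidised.
Stereochemistry: C2 and C2' are hemiketal carbons that form without control. The 2R,2'R isomer is taken from the stereoisomer mixture by chiral-phase chromatography, and the rest is re-equilibrated through the open diketone and recycled.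

Key step: step 7

Assumption: the structure fixes C2 and C2' (both R) but not the sense of the tetra-ortho-substituted C7–C7' axis, so the axis is carried racemic and either atropisomer with 2R,2'R centres counts as the target; because the hemiketal carbons can epimerise by ring opening, the final compound is handled cold in neutral or weakly acidic media.

**Route**

Step 1
Reactants: 1 flopropione, 1-(2,4,6-trihydroxyphenyl)propan-1-one (commercial)
Product: 2 1-[4-(benzyloxy)-2,6-dihydroxyphenyl]propan-1-one
Conditions: BnBr (1.0 equiv), K2CO3 (1.1 equiv), acetone, reflux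
Reagents that add atoms: benzyl bromide, BrCc1ccccc1
Why: Williamson etherification under weak base picks the hydroxyl para to the ketone, which is the most acidic one and the only one not hydrogen-bonded to the carbonyl group, as is usual for acylphloroglucinols, and one equivalent of halide limits dialkylation.

Step 2
Reactants: 2 1-[4-(benzyloxy)-2,6-dihydroxyphenyl]propan-1-one
Product: 3 1-[4-(benzyloxy)-2-hydroxy-6-methoxyphenyl]propan-1-one
Conditions: MeI (1.1 equiv), K2CO3 (1.2 equiv), acetone, reflux
Reagents that add atoms: iodomethane, CI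
Why: In this second Williamson etherification the two remaining hydroxyls are equivalent, and once one is methylated the last one is locked in a strong hydrogen bond to the ketone and resists MeI/K2CO3, which is the standard way to 2-hydroxy-4,6-dialkoxyaryl ketones.

Step 3
Reactants: 3 1-[4-(benzyloxy)-2-hydroxy-6-methoxyphenyl]propan-1-one
Product: 4 1-[4-(benzyloxy)-2-hydroxy-3-iodo-6-methoxyphenyl]propan-1-one
Conditions: NIS (1.05 equiv), TFA (cat.), MeCN, 0 °C to rt, dark
Reagents that add atoms: N-iodosuccinimide, O=C1CCC(=O)N1I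
Why: Electrophilic aromatic iodination of 2-hydroxy-4,6-dialkoxyaryl ketones goes to C3, ortho to the free chelated phenol and next to the small OH, rather than to C5 between two alkoxy groups, which puts iodine on the future C7.

Step 4
Reactants: 4 1-[4-(benzyloxy)-2-hydroxy-3-iodo-6-methoxyphenyl]propan-1-one
Product: 5 1-[4-(benzyloxy)-3-iodo-6-methoxy-2-(methoxymethoxy)phenyl]propan-1-one
Conditions: NaH (1.2 equiv), MOMCl (1.3 equiv), DMF, 0 °C to rt
Reagents that add atoms: chloromethyl methyl ether, COCCl
Why: O-alkylation of the sodium phenoxide (Williamson type) masks the acidic OH that would protonate the arylcopper species of the next step, and full deprotonation with NaH overcomes the chelation and the crowding of this phenol.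

Step 5
Reactants: 5 1-[4-(benzyloxy)-3-iodo-6-methoxy-2-(methoxymethoxy)phenyl]propan-1-one (two molecules)
Product: 6 1,1'-[6,6'-bis(benzyloxy)-4,4'-dimethoxy-2,2'-bis(methoxymethoxy)biphenyl-3,3'-diyl]bis(propan-1-one) (racemic axis)
Conditions: activated Cu bronze (10 equiv), DMF, 150 °C, Ar
Reagents that add atoms: none
Why: The classical Ullmann reductive homocoupling of a 2,6-dialkoxyaryl iodide, a reaction type proven for tetra-ortho-oxygenated 3,3'-diacylbiphenyls, forms the C7–C7' bond as a racemic axis, and ethers, acetals and ketones tolerate copper in hot DMF.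

Step 6
Reactants: 6 1,1'-[6,6'-bis(benzyloxy)-4,4'-dimethoxy-2,2'-bis(methoxymethoxy)biphenyl-3,3'-diyl]bis(propan-1-one)
Product: 7 1,1'-[6,6'-bis(benzyloxy)-2,2'-dihydroxy-4,4'-dimethoxybiphenyl-3,3'-diyl]bis(propan-1-one)
Conditions: conc. HCl (cat.), MeOH–THF, 50 °C
Reagents that add atoms: none
Why: Acid-catalysed acetal exchange with methanol removes the MOM groups, which leave especially easily ortho to a ketone, while the benzyl and methyl ethers are untouched.

Step 7
Reactants: 7 1,1'-[6,6'-bis(benzyloxy)-2,2'-dihydroxy-4,4'-dimethoxybiphenyl-3,3'-diyl]bis(propan-1-one)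
Product: 9 1,1'-[6,6'-bis(benzyloxy)-2,2',5,5'-tetrahydroxy-4,4'-dimethoxybiphenyl-3,3'-diyl]bis(propan-1-one), via dipotassium 5,5'-bis(aryl sulfate) 8 (not isolated)
Conditions: K2S2O8 (2.6 equiv, in portions), 10% aq NaOH–pyridine, 10–20 °C, Ar; HCl to pH 4, Et2O wash (recovers 7); aqueous phase, 2 M HCl, 75 °C, Ar
Reagents that add atoms: potassium peroxodisulfate, [K+].[K+].[O-]S(=O)(=O)OOS(=O)(=O)[O-]
Why: In alkali each chelated phenol at biphenyl C2/C2' (C7a–OH in benzofuranone numbering) is a phenolate whose para carbon C5 attacks a peroxide oxygen of peroxodisulfate and expels sulfate, and the cyclohexadienone so formed tautomerises to the aryl sulfate 8. This is the Elbs persulfate oxidation, and its closest precedent is the conversion of 2-hydroxy-4,6-dialkoxyacetophenones, benzyl ethers included, into the 2,5-dihydroxy ketones. Each sulfate ester masks the new oxygen as an anionic, electron-withdrawing group, which shields the hydroquinone level from further oxidation until the acid hydrolysis (S–O cleavage) and keeps the half-oxidised biaryl in solution so that the second ring can react. No ring closes and no stereocentre forms, and the racemic axis is untouched. The step needs attack at the para carbon only: both ortho carbons of each phenolate are blocked (acyl-bearing carbon and biaryl carbon) and C5 is the sole ring C–H, so positional isomers are excluded, while benzyl ethers and ketones should be inert to persulfate at or below room temperature. Unchanged 7 and the mono-oxidised biaryl are the expected companions and would be recovered and resubmitted.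

Step 8
Reactants: 9 1,1'-[6,6'-bis(benzyloxy)-2,2',5,5'-tetrahydroxy-4,4'-dimethoxybiphenyl-3,3'-diyl]bis(propan-1-one)
Product: 10 1,1'-[6,6'-bis(benzyloxy)-2,2'-dihydroxy-4,4',5,5'-tetramethoxybiphenyl-3,3'-diyl]bis(propan-1-one)
Conditions: MeI (2.2 equiv), K2CO3 (2.4 equiv), acetone, reflux, Ar
Reagents that add atoms: iodomethane, CI
Why: Williamson etherification with a weak base methylates only the two new C5 hydroxyls, because the C2/C2' hydroxyls are chelated to the ketones and buried next to the axis, as in the known partial methylation of 2,5-dihydroxy-4,6-dialkoxyaryl ketones.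

Step 9
Reactants: 10 1,1'-[6,6'-bis(benzyloxy)-2,2'-dihydroxy-4,4',5,5'-tetramethoxybiphenyl-3,3'-diyl]bis(propan-1-one)
Product: 12 6,6'-bis(benzyloxy)-2,2'-dihydroxy-4,4',5,5'-tetramethoxy-2,2'-dimethyl-[7,7'-bibenzofuran]-3,3'(2H,2'H)-dione (stereoisomer mixture), via bis(1,2-diketone) 11 (not isolated)
Conditions: SeO2 (3 equiv), 1,4-dioxane–H2O (20:1), 100 °C
Reagents that add atoms: selenium dioxide, O=[Se]=O
Why: The Riley oxidation turns the α-CH2 of each aryl ethyl ketone into a carbonyl group through its enol, and the neighbouring phenol then adds to the new methyl ketone (5-exo-trig hemiketalisation), which closes both furanone rings, removes the methyl ketone from further oxidation and creates C2 and C2' without control, while the fully substituted arenes offer no site for electrophilic selenium.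

Step 10
Reactants: 12 6,6'-bis(benzyloxy)-2,2'-dihydroxy-4,4',5,5'-tetramethoxy-2,2'-dimethyl-[7,7'-bibenzofuran]-3,3'(2H,2'H)-dione (stereoisomer mixture)
Product: 13 2,2',6,6'-tetrahydroxy-4,4',5,5'-tetramethoxy-2,2'-dimethyl-[7,7'-bibenzofuran]-3,3'(2H,2'H)-dione (stereoisomer mixture)
Conditions: H2 (1 atm), 10% Pd/C, EtOAc, rt
Reagents that add atoms: none
Why: Catalytic hydrogenolysis cleaves the two aryl benzyl ethers under neutral conditions, and the electron-rich ring ketones, the methyl ethers and the closed hemiketals should not be reduced at atmospheric pressure.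

Step 11
Reactants: 13 2,2',6,6'-tetrahydroxy-4,4',5,5'-tetramethoxy-2,2'-dimethyl-[7,7'-bibenzofuran]-3,3'(2H,2'H)-dione (stereoisomer mixture)
Product: 14 (2R,2'R)-2,2',6,6'-tetrahydroxy-4,4',5,5'-tetramethoxy-2,2'-dimethyl-[7,7'-bibenzofuran]-3,3'(2H,2'H)-dione (target)
Conditions: preparative HPLC, immobilised amylose tris(3,5-dimethylphenylcarbamate) phase, n-hexane–iPrOH–HCO2H (0.1%), 10 °C; unwanted fractions: Et3N (cat.), MeCN, rt, then re-injection
Reagents that add atoms: none
Why: Resolution on a chiral stationary phase separates the isomers that differ at C2, C2' and the axis, the 2R,2'R fractions would be recognised by ECD comparison with calculation or by X-ray analysis, and since the hemiketals interconvert through the open diketone under base catalysis the unwanted fractions can be re-equilibrated and recycled.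

**Compound list**

1 | flopropione, 1-(2,4,6-trihydroxyphenyl)propan-1-one | CCC(=O)c1c(O)cc(O)cc1O | starting material
2 | 1-[4-(benzyloxy)-2,6-dihydroxyphenyl]propan-1-one | CCC(=O)c1c(O)cc(OCc2ccccc2)cc1O | intermediate
3 | 1-[4-(benzyloxy)-2-hydroxy-6-methoxyphenyl]propan-1-one | CCC(=O)c1c(O)cc(OCc2ccccc2)cc1OC | intermediate
4 | 1-[4-(benzyloxy)-2-hydroxy-3-iodo-6-methoxyphenyl]propan-1-one | CCC(=O)c1c(O)c(I)c(OCc2ccccc2)cc1OC | intermediate
5 | 1-[4-(benzyloxy)-3-iodo-6-methoxy-2-(methoxymethoxy)phenyl]propan-1-one | CCC(=O)c1c(OCOC)c(I)c(OCc2ccccc2)cc1OC | intermediate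
6 | 1,1'-[6,6'-bis(benzyloxy)-4,4'-dimethoxy-2,2'-bis(methoxymethoxy)biphenyl-3,3'-diyl]bis(propan-1-one), racemic axis | CCC(=O)c1c(OCOC)c(-c2c(OCOC)c(C(=O)CC)c(OC)cc2OCc2ccccc2)c(OCc2ccccc2)cc1OC | intermediate
7 | 1,1'-[6,6'-bis(benzyloxy)-2,2'-dihydroxy-4,4'-dimethoxybiphenyl-3,3'-diyl]bis(propan-1-one) | CCC(=O)c1c(O)c(-c2c(O)c(C(=O)CC)c(OC)cc2OCc2ccccc2)c(OCc2ccccc2)cc1OC | intermediate
8 | dipotassium 5,5'-bis(aryl sulfate) of 9 | CCC(=O)c1c(O)c(-c2c(O)c(C(=O)CC)c(OC)c(OS(=O)(=O)[O-])c2OCc2ccccc2)c(OCc2ccccc2)c(OS(=O)(=O)[O-])c1OC.[K+].[K+] | intermediate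
9 | 1,1'-[6,6'-bis(benzyloxy)-2,2',5,5'-tetrahydroxy-4,4'-dimethoxybiphenyl-3,3'-diyl]bis(propan-1-one) | CCC(=O)c1c(O)c(-c2c(O)c(C(=O)CC)c(OC)c(O)c2OCc2ccccc2)c(OCc2ccccc2)c(O)c1OC | intermediate
10 | 1,1'-[6,6'-bis(benzyloxy)-2,2'-dihydroxy-4,4',5,5'-tetramethoxybiphenyl-3,3'-diyl]bis(propan-1-one) | CCC(=O)c1c(O)c(-c2c(O)c(C(=O)CC)c(OC)c(OC)c2OCc2ccccc2)c(OCc2ccccc2)c(OC)c1OC | intermediate
11 | 1,1'-[6,6'-bis(benzyloxy)-2,2'-dihydroxy-4,4',5,5'-tetramethoxybiphenyl-3,3'-diyl]bis(propane-1,2-dione) | CC(=O)C(=O)c1c(O)c(-c2c(O)c(C(=O)C(C)=O)c(OC)c(OC)c2OCc2ccccc2)c(OCc2ccccc2)c(OC)c1OC | intermediate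
12 | 6,6'-bis(benzyloxy)-2,2'-dihydroxy-4,4',5,5'-tetramethoxy-2,2'-dimethyl-[7,7'-bibenzofuran]-3,3'(2H,2'H)-dione, stereoisomer mixture | COc1c(OCc2ccccc2)c(-c2c(OCc3ccccc3)c(OC)c(OC)c3c2OC(C)(O)C3=O)c2c(c1OC)C(=O)C(C)(O)O2 | intermediate
13 | 2,2',6,6'-tetrahydroxy-4,4',5,5'-tetramethoxy-2,2'-dimethyl-[7,7'-bibenzofuran]-3,3'(2H,2'H)-dione, stereoisomer mixture | COc1c(O)c(-c2c(O)c(OC)c(OC)c3c2OC(C)(O)C3=O)c2c(c1OC)C(=O)C(C)(O)O2 | intermediate
14 | (2R,2'R)-2,2',6,6'-tetrahydroxy-4,4',5,5'-tetramethoxy-2,2'-dimethyl-[7,7'-bibenzofuran]-3,3'(2H,2'H)-dione | COc1c(O)c(-c2c(O)c(OC)c(OC)c3c2O[C@@](C)(O)C3=O)c2c(c1OC)C(=O)[C@](C)(O)O2 | target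

**Step count**

Total step count: 11. Longest linear sequence: 11 (from 1; the two halves are joined by homocoupling in step 5).

**Steps most likely to fail**

Step 7. The second ring may be oxidised incompletely, and radical side paths of persulfate may degrade the electron-rich phenolates in alkali, so that little of the doubly oxygenated biaryl comes through.
- The fallback replaces the C–H oxygenation by halogenation and copper-mediated C–O coupling.
- Setting out from 7, NBS (MeCN, 0 °C) should brominate the only free ring positions to give the 5,5'-dibromide F1.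
- NaOMe with CuBr in DMF–MeOH at about 110 °C, the Ullmann-type methoxylation used on bromohydroxybenzaldehydes, should exchange both bromines for methoxy groups.
- This comes back to the route at 10 and bypasses 9.

Step 11. C2 and C2' may epimerise by ring–chain tautomerism on the column or on concentration, and up to six stereoisomers may overlap, so that collected fractions lose configurational purity.
- The fallback fixes the configuration before the separation.
- Setting out from 12, benzyl chloroformate (pyridine, DMAP, CH2Cl2, 0 °C) should acylate both hemiketal hydroxyls to give the bis(benzyl carbonate) mixture F2, which can no longer open to the diketone.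
- Chiral-phase chromatography of this stable material should give the (2S,2'S)-bis(benzyl carbonate) F3. Its descriptors change only because the carbonate oxygen outranks O1, and the spatial arrangement is that of the target.
- Neutral hydrogenolysis (H2, Pd/C, EtOAc) should remove both carbonates and both benzyl ethers without touching a bond at C2, which comes back to the route at 14.

Step 9. The twisted, chelated ketones may enolise sluggishly, SeO2 may attack the free phenols or the benzylic ethers, and selenium may be retained in the product.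
- The fallback builds the furanone rings by substitution and oxidises afterwards.
- Setting out from 10, CuBr2 (EtOAc–CHCl3, reflux) should give the bis(α-bromo ketone) F4.
- K2CO3 in acetone should close both rings by 5-exo-tet displacement to the bis(2-methylbenzofuran-3(2H)-one) F5.
- Enolate hydroxylation (KHMDS, THF, −78 °C, then 2-(phenylsulfonyl)-3-phenyloxaziridine) should place the hydroxyl on C2 and C2', which comes back to the route at 12.

**Further compounds**

F1 | step 7 | 1,1'-[6,6'-bis(benzyloxy)-5,5'-dibromo-2,2'-dihydroxy-4,4'-dimethoxybiphenyl-3,3'-diyl]bis(propan-1-one) | CCC(=O)c1c(O)c(-c2c(O)c(C(=O)CC)c(OC)c(Br)c2OCc2ccccc2)c(OCc2ccccc2)c(Br)c1OC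
F2 | step 11 | 2,2'-bis-O-(benzyloxycarbonyl) derivative of 12, stereoisomer mixture | COc1c(OCc2ccccc2)c(-c2c(OCc3ccccc3)c(OC)c(OC)c3c2OC(C)(OC(=O)OCc2ccccc2)C3=O)c2c(c1OC)C(=O)C(C)(OC(=O)OCc1ccccc1)O2
F3 | step 11 | (2S,2'S)-2,2'-bis-O-(benzyloxycarbonyl) derivative of 12 | COc1c(OCc2ccccc2)c(-c2c(OCc3ccccc3)c(OC)c(OC)c3c2O[C@@](C)(OC(=O)OCc2ccccc2)C3=O)c2c(c1OC)C(=O)[C@](C)(OC(=O)OCc1ccccc1)O2
F4 | step 9 | 1,1'-[6,6'-bis(benzyloxy)-2,2'-dihydroxy-4,4',5,5'-tetramethoxybiphenyl-3,3'-diyl]bis(2-bromopropan-1-one), stereoisomer mixture | CC(Br)C(=O)c1c(O)c(-c2c(O)c(C(=O)C(C)Br)c(OC)c(OC)c2OCc2ccccc2)c(OCc2ccccc2)c(OC)c1OC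
F5 | step 9 | 6,6'-bis(benzyloxy)-4,4',5,5'-tetramethoxy-2,2'-dimethyl-[7,7'-bibenzofuran]-3,3'(2H,2'H)-dione, stereoisomer mixture | COc1c(OCc2ccccc2)c(-c2c(OCc3ccccc3)c(OC)c(OC)c3c2OC(C)C3=O)c2c(c1OC)C(=O)C(C)O2
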